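**Plan**

1. Retrosynthetic cuts, in order: the C15–O malonate ester; C11–C12 (mixed Kolbe coupling); ring A at C4–C18 (hydroxymethylation), C4–C5 and C10–C1 (annulation); ring B at C8–C9; then C9=C11 (olefination) and C5–C10 (aldol).
2. Enabling feature: in ring B, C8 is a tertiary carbinol carrying a methyl group and is bonded to C9, whose substituent is the C11 methylene. This pattern maps onto a C8 methyl ketone and the β-carbon (C9) of a C9=C11–C12 enoate.
3. Forward order: open chain (aldol, olefination, Wacker oxidation), ring B by cathodic closure, C12–C15 chain by Kolbe coupling, ring A by Robinson annulation and reductive hydroxymethylation, then C3 deoxygenation and malonylation.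
4. Stereochemistry: C10 and C5 from the oxazolidinone auxiliary; C9 and C8 relayed from them through the chair cyclisation; quaternary C10 by Michael addition anti to the C11 arm; C5 and C4 by reduction and aldol anti to the angular methyl.
5. C13 comes from methyl hydrogen (R)-3-methylglutarate with its two ends exchanged, because coupling through the native acid end would give the C13 epimer.

Key step: step 7

Remarks: labdane numbering (C1–C20, as in the target) is used for every intermediate. Assumption: 11, 12 and 13 are written as open trans γ-hydroxy esters; if any of them closes to the γ-lactone, the hydroxide treatment in step 13 converges both forms on carboxylate 18.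

**Route**

Step 1
Reactants: 1 (R)-4-benzyl-3-propionyloxazolidin-2-one; 2 pent-4-enal
Product: 4 (R)-4-benzyl-3-[(2R,3S)-3-hydroxy-2-methylhept-6-enoyl]oxazolidin-2-one, via (Z)-dibutylboron enolate 3 (not isolated)
Conditions: Bu2BOTf, Et3N, CH2Cl2, 0 °C; then 2, −78 → 0 °C; pH 7 buffer, MeOH, 30% H2O2, 0 °C
Reagents that add atoms: none
Why: Evans syn aldol: the (Z)-boron enolate 3 should react through a Zimmerman–Traxler chair on the enolate face away from the benzyl group, setting C10 and C5 as the (2R,3S) syn pair.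

Step 2
Reactants: 4 (R)-4-benzyl-3-[(2R,3S)-3-hydroxy-2-methylhept-6-enoyl]oxazolidin-2-one
Product: 5 (R)-4-benzyl-3-[(2R,3S)-3-(tert-butyldimethylsilyloxy)-2-methylhept-6-enoyl]oxazolidin-2-one
Conditions: TBSOTf, 2,6-lutidine, CH2Cl2, 0 °C
Reagents that add atoms: tert-butyldimethylsilyl triflate, CC(C)(C)[Si](C)(C)OS(=O)(=O)C(F)(F)F
Why: Silylation of a secondary alcohol with a silyl triflate and a hindered base is fast at 0 °C and should not trigger retro-aldol cleavage; no stereocentre is touched.

Step 3
Reactants: 5 (R)-4-benzyl-3-[(2R,3S)-3-(tert-butyldimethylsilyloxy)-2-methylhept-6-enoyl]oxazolidin-2-one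
Product: 6 (2S,3S)-3-(tert-butyldimethylsilyloxy)-2-methylhept-6-en-1-ol
Conditions: LiBH4, MeOH (1.1 equiv), THF, 0 °C
Reagents that add atoms: none
Why: Reductive auxiliary removal: LiBH4 attacks the exocyclic imide carbonyl and releases the recoverable oxazolidinone, and C10 is not epimerised because no enolisable carbonyl remains.

Step 4
Reactants: 6 (2S,3S)-3-(tert-butyldimethylsilyloxy)-2-methylhept-6-en-1-ol
Product: 7 (2R,3S)-3-(tert-butyldimethylsilyloxy)-2-methylhept-6-enal
Conditions: Dess–Martin periodinane, CH2Cl2, 0 °C → rt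
Reagents that add atoms: none
Why: Dess–Martin oxidation of a primary alcohol stops at the aldehyde under near-neutral conditions, so the α-stereocentre C10 should be kept.

Step 5
Reactants: 7 (2R,3S)-3-(tert-butyldimethylsilyloxy)-2-methylhept-6-enal; 8 trimethyl phosphonoacetate
Product: 9 methyl (2E,4S,5S)-5-(tert-butyldimethylsilyloxy)-4-methylnona-2,8-dienoate
Conditions: LiCl, i-Pr2NEt, MeCN, rt
Reagents that add atoms: none
Why: Horner–Wadsworth–Emmons olefination under the LiCl/amine (Masamune–Roush) conditions is E-selective and mild enough for an α-branched, epimerisable aldehyde.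

Step 6
Reactants: 9 methyl (2E,4S,5S)-5-(tert-butyldimethylsilyloxy)-4-methylnona-2,8-dienoate
Product: 10 methyl (2E,4S,5S)-5-(tert-butyldimethylsilyloxy)-4-methyl-8-oxonon-2-enoate
Conditions: PdCl2 (10 mol %), CuCl, O2 (1 atm), DMF/H2O 7:1, rt
Reagents that add atoms: water, O
Why: Wacker–Tsuji oxidation: hydroxypalladation of the monosubstituted alkene follows Markovnikov orientation to give the C8 methyl ketone, while the electron-poor disubstituted enoate should not react.

Step 7
Reactants: 10 methyl (2E,4S,5S)-5-(tert-butyldimethylsilyloxy)-4-methyl-8-oxonon-2-enoate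
Product: 11 methyl 2-[(1S,2S,5S,6S)-5-(tert-butyldimethylsilyloxy)-2-hydroxy-2,6-dimethylcyclohexyl]acetate
Conditions: divided cell, Pb cathode, Pt anode, Et4NOTs (0.1 M) in DMF, dimethyl malonate (2 equiv), −2.3 V vs SCE, 2 F/mol, substrate 0.02 M, 10 °C
Reagents that add atoms: none
Why: At the first reduction wave the conjugated ester (C9=C11–C12) accepts one electron while the saturated C8 ketone is not yet reduced, and the β-carbon C9 of the radical anion adds to the C8 carbonyl; a second electron and protons from dimethyl malonate then give the γ-hydroxy ester. The closest known reaction type is the electroreductive cyclisation of ketones tethered to α,β-unsaturated esters, whose chemical counterpart is the SmI2 ketyl–olefin cyclisation. Ring B closes in the 6-exo-trig mode at the carbonyl carbon (new bond C8–C9, ring atoms C5, C6, C7, C8, C9, C10). C9 is controlled by the C10 methyl and the C5 silyloxy group, which sit equatorial in the chair transition state and place the enoate arm equatorial, trans to the C10 methyl; C8 is controlled by the same chair, in which the developing alkoxide should turn away from the electron-rich enoate (oxygen equatorial and trans to C11, methyl axial). The step needs reduction of the enoate in preference to the ketone and ring closure faster than protonation or dimerisation of the radical anion; the potential gap between the two carbonyl groups, the weak carbon acid and high dilution should secure this, and the same buffer keeps electrogenerated base from the γ-hydrogen at C10.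

Step 8
Reactants: 11 methyl 2-[(1S,2S,5S,6S)-5-(tert-butyldimethylsilyloxy)-2-hydroxy-2,6-dimethylcyclohexyl]acetate
Product: 12 methyl 2-[(1S,2S,5S,6S)-2,5-dihydroxy-2,6-dimethylcyclohexyl]acetate
Conditions: HF·pyridine, pyridine, THF, 0 °C → rt
Reagents that add atoms: none
Why: Buffered fluoride desilylation cleaves the secondary silyl ether without dehydrating the tertiary C8 alcohol; no stereocentre is touched.

Step 9
Reactants: 12 methyl 2-[(1S,2S,5S,6S)-2,5-dihydroxy-2,6-dimethylcyclohexyl]acetate
Product: 13 methyl 2-[(1S,2S,6S)-2-hydroxy-2,6-dimethyl-5-oxocyclohexyl]acetate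
Conditions: Dess–Martin periodinane, CH2Cl2, rt
Reagents that add atoms: none
Why: Dess–Martin oxidation converts the secondary C5 alcohol into the ketone and cannot oxidise the tertiary C8 alcohol; the C10 methyl remains in its stable equatorial position.

Step 10
Reactants: 14 methyl hydrogen (R)-3-methylglutarate
Product: 15 methyl (R)-5-hydroxy-3-methylpentanoate
Conditions: BH3·SMe2, THF, 0 °C → rt; MeOH quench
Reagents that add atoms: none
Why: Chemoselective borane reduction: the free acid is reduced through an acyloxyborane much faster than the methyl ester, so the former acid terminus becomes C15 and C13 is not involved.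

Step 11
Reactants: 15 methyl (R)-5-hydroxy-3-methylpentanoate
Product: 16 methyl (R)-3-methyl-5-(triisopropylsilyloxy)pentanoate
Conditions: TIPSCl, imidazole, DMF, rt
Reagents that add atoms: triisopropylsilyl chloride, CC(C)[Si](Cl)(C(C)C)C(C)C
Why: Standard silylation of a primary alcohol; done promptly it forestalls lactonisation of the δ-hydroxy ester.

Step 12
Reactants: 16 methyl (R)-3-methyl-5-(triisopropylsilyloxy)pentanoate
Product: 17 (R)-3-methyl-5-(triisopropylsilyloxy)pentanoic acid
Conditions: LiOH, THF/H2O, rt; then 1 M HCl to pH 4, 0 °C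
Reagents that add atoms: lithium hydroxide, [Li+].[OH-]
Why: Saponification frees the carboxyl group at the former ester end and leaves the hindered silyl ether intact, which completes the exchange of the two glutarate termini.

Step 13
Reactants: 13 methyl 2-[(1S,2S,6S)-2-hydroxy-2,6-dimethyl-5-oxocyclohexyl]acetate; 17 (R)-3-methyl-5-(triisopropylsilyloxy)pentanoic acid
Product: 19 (2S,3S,4S)-4-hydroxy-2,4-dimethyl-3-[(3S)-3-methyl-5-(triisopropylsilyloxy)pentyl]cyclohexan-1-one, via potassium carboxylate 18 (not isolated)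
Conditions: KOH (1.0 equiv), MeOH/H2O, rt, concentrate; then 17 (6 equiv), MeOH, undivided cell, Pt anode, Pt cathode, constant current (ca. 0.2 A cm−2), 25–35 °C
Reagents that add atoms: none
Why: Mixed Kolbe electrolysis: anodic decarboxylation of the two carboxylates at platinum gives the primary C11 and C12 radicals, which should cross-couple when acid 17 is in excess; C13 is not a radical centre and keeps its configuration, and loss of the carboxyl carbon removes any later lactonisation with the C8 alcohol.

Step 14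
Reactants: 19 (2S,3S,4S)-4-hydroxy-2,4-dimethyl-3-[(3S)-3-methyl-5-(triisopropylsilyloxy)pentyl]cyclohexan-1-one; 20 ethyl vinyl ketone
Product: 22 (4aS,5S,6S)-6-hydroxy-1,4a,6-trimethyl-5-[(3S)-3-methyl-5-(triisopropylsilyloxy)pentyl]-4,4a,5,6,7,8-hexahydronaphthalen-2(3H)-one, via Michael adduct 21 (not isolated)
Conditions: NaOMe, MeOH, 0 °C → rt; then 65 °C
Reagents that add atoms: none
Why: Robinson annulation: under equilibrating alkoxide conditions the more substituted C10 enolate should add to the vinyl ketone on the face opposite the C11 arm (and opposite the axial C8 methyl), making C10 quaternary with its methyl cis to C11, and the 1,5-diketone then closes ring A by aldol condensation.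

Step 15
Reactants: 22 (4aS,5S,6S)-6-hydroxy-1,4a,6-trimethyl-5-[(3S)-3-methyl-5-(triisopropylsilyloxy)pentyl]-4,4a,5,6,7,8-hexahydronaphthalen-2(3H)-one
Product: 24 (1S,4aR,5S,6S,8aS)-6-hydroxy-1-(hydroxymethyl)-1,4a,6-trimethyl-5-[(3S)-3-methyl-5-(triisopropylsilyloxy)pentyl]octahydronaphthalen-2(1H)-one, via dilithium enolate 23 (not isolated)
Conditions: Li, NH3(l)/THF, −78 → −33 °C; isoprene; evaporate NH3; THF, −78 °C, CH2O (g); aq NH4Cl
Reagents that add atoms: formaldehyde, C=O
Why: Dissolving-metal enone reduction with regiospecific enolate trapping (reductive hydroxymethylation): protonation at C5 anti to the angular methyl, with the C8 hydroxyl as the single proton source, should give the trans ring fusion, and formaldehyde should add to the C3–C4 enolate on the face opposite that methyl, placing the hydroxymethyl group equatorial at C4.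

Step 16
Reactants: 24 (1S,4aR,5S,6S,8aS)-6-hydroxy-1-(hydroxymethyl)-1,4a,6-trimethyl-5-[(3S)-3-methyl-5-(triisopropylsilyloxy)pentyl]octahydronaphthalen-2(1H)-one
Product: 25 (1S,4aR,5S,6S,8aS)-1-(benzyloxymethyl)-6-hydroxy-1,4a,6-trimethyl-5-[(3S)-3-methyl-5-(triisopropylsilyloxy)pentyl]octahydronaphthalen-2(1H)-one
Conditions: 2-benzyloxy-1-methylpyridinium triflate, MgO, PhCF3, 85 °C
Reagents that add atoms: 2-benzyloxy-1-methylpyridinium triflate, C[n+]1ccccc1OCc1ccccc1.[O-]S(=O)(=O)C(F)(F)F
Why: Benzyl transfer from the pyridinium salt runs under neutral conditions, so the β-hydroxy ketone should not lose formaldehyde by retro-aldol cleavage, and the primary alcohol reacts ahead of the hindered tertiary one.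

Step 17
Reactants: 25 (1S,4aR,5S,6S,8aS)-1-(benzyloxymethyl)-6-hydroxy-1,4a,6-trimethyl-5-[(3S)-3-methyl-5-(triisopropylsilyloxy)pentyl]octahydronaphthalen-2(1H)-one
Product: 26 (1S,4aR,5S,6S,8aS)-1-(benzyloxymethyl)-6-hydroxy-5-[(3S)-5-hydroxy-3-methylpentyl]-1,4a,6-trimethyloctahydronaphthalen-2(1H)-one
Conditions: TBAF, THF, rt
Reagents that add atoms: none
Why: Fluoride desilylation removes the primary triisopropylsilyl ether before the hot alkali of the next step; benzyl ether, ketone and tertiary alcohol are inert to fluoride.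

Step 18
Reactants: 26 (1S,4aR,5S,6S,8aS)-1-(benzyloxymethyl)-6-hydroxy-5-[(3S)-5-hydroxy-3-methylpentyl]-1,4a,6-trimethyloctahydronaphthalen-2(1H)-one
Product: 28 (1S,2S,4aS,5S,8aR)-5-(benzyloxymethyl)-1-[(3S)-5-hydroxy-3-methylpentyl]-2,5,8a-trimethyldecahydronaphthalen-2-ol, via hydrazone 27 (not isolated)
Conditions: N2H4·H2O, KOH, diethylene glycol, 130 °C; then 200 °C
Reagents that add atoms: none
Why: Wolff–Kishner reduction (Huang-Minlon procedure): the hydrazone loses dinitrogen in hot alkali to give the C3 methylene, the benzyl ether and free alcohols tolerate the conditions, and the quaternary C4 cannot epimerise.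

Step 19
Reactants: 28 (1S,2S,4aS,5S,8aR)-5-(benzyloxymethyl)-1-[(3S)-5-hydroxy-3-methylpentyl]-2,5,8a-trimethyldecahydronaphthalen-2-ol; 29 benzyl hydrogen malonate
Product: 30 benzyl (3S)-5-[(1S,2S,4aS,5S,8aR)-5-(benzyloxymethyl)-2-hydroxy-2,5,8a-trimethyldecahydronaphthalen-1-yl]-3-methylpentyl malonate
Conditions: DCC, DMAP (cat.), CH2Cl2, 0 °C → rt
Reagents that add atoms: none
Why: Steglich esterification: the carbodiimide-activated half-ester acylates the unhindered primary C15 alcohol, while the tertiary C8 alcohol is unreactive and C18 is blocked.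

Step 20
Reactants: 30 benzyl (3S)-5-[(1S,2S,4aS,5S,8aR)-5-(benzyloxymethyl)-2-hydroxy-2,5,8a-trimethyldecahydronaphthalen-1-yl]-3-methylpentyl malonate
Product: 31 3-{[(3S)-5-[(1S,2S,4aS,5S,8aR)-2-hydroxy-5-(hydroxymethyl)-2,5,8a-trimethyldecahydronaphthalen-1-yl]-3-methylpentyl]oxy}-3-oxopropanoic acid
Conditions: H2 (1 atm), Pd/C (10 wt %), EtOAc, rt
Reagents that add atoms: none
Why: Hydrogenolysis over palladium cleaves the benzyl ester and the benzyl ether in one operation under neutral conditions that should leave the malonic half-ester and the tertiary alcohol intact.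

**Compound list**

1 | (R)-4-benzyl-3-propionyloxazolidin-2-one | CCC(=O)N1[C@H](Cc2ccccc2)COC1=O | starting material
2 | pent-4-enal | C=CCCC=O | starting material
3 | (Z)-dibutylboron enolate of 1 | CCCCB(CCCC)O/C(=C\C)N1[C@H](Cc2ccccc2)COC1=O | intermediate
4 | (R)-4-benzyl-3-[(2R,3S)-3-hydroxy-2-methylhept-6-enoyl]oxazolidin-2-one | O=C1OC[C@@H](Cc2ccccc2)N1C(=O)[C@H](C)[C@@H](O)CCC=C | intermediate
5 | (R)-4-benzyl-3-[(2R,3S)-3-(tert-butyldimethylsilyloxy)-2-methylhept-6-enoyl]oxazolidin-2-one | O=C1OC[C@@H](Cc2ccccc2)N1C(=O)[C@H](C)[C@@H](O[Si](C)(C)C(C)(C)C)CCC=C | intermediate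
6 | (2S,3S)-3-(tert-butyldimethylsilyloxy)-2-methylhept-6-en-1-ol | OC[C@H](C)[C@@H](O[Si](C)(C)C(C)(C)C)CCC=C | intermediate
7 | (2R,3S)-3-(tert-butyldimethylsilyloxy)-2-methylhept-6-enal | O=C[C@H](C)[C@@H](O[Si](C)(C)C(C)(C)C)CCC=C | intermediate
8 | trimethyl phosphonoacetate | COC(=O)CP(=O)(OC)OC | starting material
9 | methyl (2E,4S,5S)-5-(tert-butyldimethylsilyloxy)-4-methylnona-2,8-dienoate | COC(=O)/C=C/[C@H](C)[C@@H](O[Si](C)(C)C(C)(C)C)CCC=C | intermediate
10 | methyl (2E,4S,5S)-5-(tert-butyldimethylsilyloxy)-4-methyl-8-oxonon-2-enoate | COC(=O)/C=C/[C@H](C)[C@@H](O[Si](C)(C)C(C)(C)C)CCC(C)=O | intermediate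
11 | methyl 2-[(1S,2S,5S,6S)-5-(tert-butyldimethylsilyloxy)-2-hydroxy-2,6-dimethylcyclohexyl]acetate | COC(=O)C[C@H]1[C@H](C)[C@@H](O[Si](C)(C)C(C)(C)C)CC[C@]1(C)O | intermediate
12 | methyl 2-[(1S,2S,5S,6S)-2,5-dihydroxy-2,6-dimethylcyclohexyl]acetate | COC(=O)C[C@H]1[C@H](C)[C@@H](O)CC[C@]1(C)O | intermediate
13 | methyl 2-[(1S,2S,6S)-2-hydroxy-2,6-dimethyl-5-oxocyclohexyl]acetate | COC(=O)C[C@H]1[C@H](C)C(=O)CC[C@]1(C)O | intermediate
14 | methyl hydrogen (R)-3-methylglutarate | C[C@H](CC(=O)O)CC(=O)OC | starting material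
15 | methyl (R)-5-hydroxy-3-methylpentanoate | C[C@H](CCO)CC(=O)OC | intermediate
16 | methyl (R)-3-methyl-5-(triisopropylsilyloxy)pentanoate | C[C@H](CCO[Si](C(C)C)(C(C)C)C(C)C)CC(=O)OC | intermediate
17 | (R)-3-methyl-5-(triisopropylsilyloxy)pentanoic acid | C[C@H](CCO[Si](C(C)C)(C(C)C)C(C)C)CC(=O)O | intermediate
18 | potassium 2-[(1S,2S,6S)-2-hydroxy-2,6-dimethyl-5-oxocyclohexyl]acetate | [K+].[O-]C(=O)C[C@H]1[C@H](C)C(=O)CC[C@]1(C)O | intermediate
19 | (2S,3S,4S)-4-hydroxy-2,4-dimethyl-3-[(3S)-3-methyl-5-(triisopropylsilyloxy)pentyl]cyclohexan-1-one | C[C@H](CCO[Si](C(C)C)(C(C)C)C(C)C)CC[C@H]1[C@H](C)C(=O)CC[C@]1(C)O | intermediate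
20 | ethyl vinyl ketone (pent-1-en-3-one) | CCC(=O)C=C | starting material
21 | (2S,3S,4S)-4-hydroxy-2,4-dimethyl-3-[(3S)-3-methyl-5-(triisopropylsilyloxy)pentyl]-2-(3-oxopentyl)cyclohexan-1-one | C[C@H](CCO[Si](C(C)C)(C(C)C)C(C)C)CC[C@H]1[C@](C)(CCC(=O)CC)C(=O)CC[C@]1(C)O | intermediate
22 | (4aS,5S,6S)-6-hydroxy-1,4a,6-trimethyl-5-[(3S)-3-methyl-5-(triisopropylsilyloxy)pentyl]-4,4a,5,6,7,8-hexahydronaphthalen-2(3H)-one | C[C@H](CCO[Si](C(C)C)(C(C)C)C(C)C)CC[C@H]1[C@]2(C)CCC(=O)C(C)=C2CC[C@]1(C)O | intermediate
23 | dilithium salt of the reduced enone 22 (C3–C4 lithium enolate, C8 lithium alkoxide, trans ring fusion) | C[C@H](CCO[Si](C(C)C)(C(C)C)C(C)C)CC[C@H]1[C@]2(C)CCC(O[Li])=C(C)[C@H]2CC[C@]1(C)O[Li] | intermediate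
24 | (1S,4aR,5S,6S,8aS)-6-hydroxy-1-(hydroxymethyl)-1,4a,6-trimethyl-5-[(3S)-3-methyl-5-(triisopropylsilyloxy)pentyl]octahydronaphthalen-2(1H)-one | C[C@H](CCO[Si](C(C)C)(C(C)C)C(C)C)CC[C@H]1[C@]2(C)CCC(=O)[C@](C)(CO)[C@H]2CC[C@]1(C)O | intermediate
25 | (1S,4aR,5S,6S,8aS)-1-(benzyloxymethyl)-6-hydroxy-1,4a,6-trimethyl-5-[(3S)-3-methyl-5-(triisopropylsilyloxy)pentyl]octahydronaphthalen-2(1H)-one | C[C@H](CCO[Si](C(C)C)(C(C)C)C(C)C)CC[C@H]1[C@]2(C)CCC(=O)[C@](C)(COCc3ccccc3)[C@H]2CC[C@]1(C)O | intermediate
26 | (1S,4aR,5S,6S,8aS)-1-(benzyloxymethyl)-6-hydroxy-5-[(3S)-5-hydroxy-3-methylpentyl]-1,4a,6-trimethyloctahydronaphthalen-2(1H)-one | C[C@H](CCO)CC[C@H]1[C@]2(C)CCC(=O)[C@](C)(COCc3ccccc3)[C@H]2CC[C@]1(C)O | intermediate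
27 | C3 hydrazone of 26 | C[C@H](CCO)CC[C@H]1[C@]2(C)CCC(=NN)[C@](C)(COCc3ccccc3)[C@H]2CC[C@]1(C)O | intermediate
28 | (1S,2S,4aS,5S,8aR)-5-(benzyloxymethyl)-1-[(3S)-5-hydroxy-3-methylpentyl]-2,5,8a-trimethyldecahydronaphthalen-2-ol | C[C@H](CCO)CC[C@H]1[C@]2(C)CCC[C@](C)(COCc3ccccc3)[C@H]2CC[C@]1(C)O | intermediate
29 | benzyl hydrogen malonate (3-(benzyloxy)-3-oxopropanoic acid) | O=C(O)CC(=O)OCc1ccccc1 | starting material
30 | benzyl (3S)-5-[(1S,2S,4aS,5S,8aR)-5-(benzyloxymethyl)-2-hydroxy-2,5,8a-trimethyldecahydronaphthalen-1-yl]-3-methylpentyl malonate | C[C@H](CCOC(=O)CC(=O)OCc1ccccc1)CC[C@H]1[C@]2(C)CCC[C@](C)(COCc3ccccc3)[C@H]2CC[C@]1(C)O | intermediate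
31 | 3-{[(3S)-5-[(1S,2S,4aS,5S,8aR)-2-hydroxy-5-(hydroxymethyl)-2,5,8a-trimethyldecahydronaphthalen-1-yl]-3-methylpentyl]oxy}-3-oxopropanoic acid (CNP0324566.1) | C[C@H](CCOC(=O)CC(=O)O)CC[C@H]1[C@]2(C)CCC[C@](C)(CO)[C@H]2CC[C@]1(C)O | target

**Step count**

Total: 20 steps. Longest linear sequence: 17 steps (steps 1–9 and 13–20, from 1 and 2 to 31). The side-chain acid 17 takes 3 steps (10–12).

**Steps most likely to fail**

Step 7 (cathodic ring closure). Two-electron saturation or hydrodimerisation of the enoate may outrun ring closure, and facial control at the ketone carbon C8 may be incomplete. The fallback sets out from 10 and returns at 11. It is a stoichiometric ketyl–olefin cyclisation with SmI2, HMPA and t-BuOH in THF at −78 → 0 °C. Here the ketone, not the enoate, is reduced, and the bulky samarium-bound ketyl oxygen should enforce the trans relationship between the C8 oxygen and the C11 arm in the same chair. The fallback makes no compound outside the list (F0).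

Step 13 (mixed Kolbe coupling). Statistical radical pairing may give mostly homodimers, and over-oxidation of the C11 radical to a cation (Hofer–Moest pathway) may erode the cross-coupled product. The fallback sets out from 17 and from carboxylate 18 and returns at 19. Acid 17 would be converted by Hunsdiecker-type bromodecarboxylation (HgO, Br2, CCl4, reflux, dark) into (R)-(4-bromo-3-methylbutoxy)triisopropylsilane F1. Carboxylate 18, made from 13 as in step 13, would then be joined to F1 by photoredox/nickel dual-catalysed decarboxylative alkyl–alkyl coupling (Ir[dF(CF3)ppy]2(dtbbpy)PF6, NiCl2·glyme, 4,4′-dimethoxy-2,2′-bipyridine, MeCN/H2O, blue light). This forms the same C11–C12 bond with one partner fixed as an electrophile, so no statistical mixture arises.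

Step 14 (Robinson annulation). Michael addition may occur through the less substituted C6 enolate, the vinyl ketone may polymerise, and aldol dehydration may stall on the hindered diketone. The fallback sets out from 19 and returns at 21, which is then closed to 22 with NaOMe in MeOH at 65 °C. Ketone 19 would be converted with TMSCl, NaI and Et3N in MeCN into the thermodynamic, tetrasubstituted silyl enol ether, with the C8 hydroxyl silylated as well: triisopropyl{[(3S)-3-methyl-5-[(1S,6S)-2,6-dimethyl-3,6-bis(trimethylsilyloxy)cyclohex-2-en-1-yl]pentyl]oxy}silane F2. A Mukaiyama–Michael addition of F2 to ethyl vinyl ketone 20 (TiCl4, CH2Cl2, −78 °C, aqueous acid work-up) fixes the site of C–C bond formation at C10 and gives diketone 21.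

**Further compounds**

F0 | step 7 | none | none
F1 | step 13 | (R)-(4-bromo-3-methylbutoxy)triisopropylsilane | C[C@H](CCO[Si](C(C)C)(C(C)C)C(C)C)CBr
F2 | step 14 | triisopropyl{[(3S)-3-methyl-5-[(1S,6S)-2,6-dimethyl-3,6-bis(trimethylsilyloxy)cyclohex-2-en-1-yl]pentyl]oxy}silane | C[C@H](CCO[Si](C(C)C)(C(C)C)C(C)C)CC[C@H]1C(C)=C(O[Si](C)(C)C)CC[C@]1(C)O[Si](C)(C)C
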